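The leftover I wanted first was the starting material still in each flask at the end, as a fraction of its charge.

| setting | ochre | amber | green |
|---|---|---|---|
| starting material | 20 mM | 20 mM | 20 mM |
| coupling partner | 1.10 equiv | 1.10 equiv | 1.10 equiv |
| protic impurity | 1.00 mM | 1.00 mM | 1.00 mM |
| catalyst | 4.9 mol% | 7.4 mol% | 11 mol% |
| time | 12 h | 12 h | 12 h |

    starting material + catalyst → catalyst + intermediate (k1 = 0.0749 L mol⁻¹ s⁻¹)
    coupling partner + catalyst + intermediate → catalyst + target (k2 = 1.77 L² mol⁻² s⁻¹)
    catalyst + target → catalyst + over-reaction product (k3 = 0.0399 L mol⁻¹ s⁻¹)
    coupling partner + protic impurity → quenched reagent (k4 = 0.142 L mol⁻¹ s⁻¹)

1. which of these there is most of at the end, counted by the starting material in it, ochre (over-reaction product / intermediate / starting material / target)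
2. which of these there is most of at the end, counted by the starting material in it, amber (over-reaction product / intermediate / starting material / target)
3. which of these there is most of at the end, counted by the starting material in it, green (over-reaction product / intermediate / starting material / target)
4. final amount of the leader among these, as a percentage of the starting material charged, in ochre
5. final amount of the leader among these, as a percentage of the starting material charged, in amber
6. final amount of the leader among these, as a percentage of the starting material charged, in green

The catalyst stands on both sides of its steps, so it stays at its charge. The starting material therefore decays pseudo-first-order. I multiplied the constant of step 1 by catalyst and time and called the product the dose: the fraction of starting material left is exp(−dose).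

First I turned the loading, which scales the dose.

ochre: dose 3.17, left 4.20 %

amber: dose 4.79, left 0.832 %

green: dose 7.12, left 0.0810 %

Next I turned the time. It scales the dose as the loading does, and it scales the other catalysed steps too.

Then came the impurity. With coupling partner at its charge, the impurity itself has a half-life of 3.70 min, shorter than the 2.6 h of starting material in ochre. So I took the impurity's charge off the partner at once, which left 1.05 of the starting material's charge as partner.

Last came the partner. I called the constant of step 2 times the partner, over the constant of step 1, the pace. With that pace, intermediate is:

(exp(−pace × dose) − exp(−dose)) / (1 − pace)

First round, partner as it stood after the impurity: pace 0.496; ochre 32.8 %, amber 16.8 %.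

That answer burns partner, so I went round again with the partner midway between its start and what the first round left.

Second round: ochre pace 0.347, intermediate 44.5 %; amber pace 0.302, intermediate 32.6 %.

Step 3 against step 1 is 0.533, above amber's pace. So I expected amber's remainder of 66.6 % to lean to over-reaction product. I committed to intermediate leading in ochre and over-reaction product in amber, and green lay further along. My hand gave no figure for over-reaction product.

The forecast gave figures: intermediate at 45 % in ochre, over-reaction product at 46 % in amber, over-reaction product at 64 % in green. Its ground was that “higher loading simply runs further along the same path”.

The simulation gave intermediate at 44.8 % in ochre, over-reaction product at 45.8 % in amber and over-reaction product at 64.5 % in green, within the forecast's margins. So the lead changed hands between ochre's dose of 3.17 and amber's of 4.79. At 12.0 h, ochre made target at 0.893 of the rate it used it up. Ochre read at 20 h has a dose of 5.28, above amber's and below green's, which leaves 0.509 % of starting material. That flask held 0.507 % of it, with over-reaction product leading at 50.6 % and intermediate at 31.5 %.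

All constants were set for the occasion; the run is a simulation.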